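Set the south run beside the flask and ask what the extra charge costs. Both receive substrate over 15 h under the same held gas, but the flask carries 0.050 M where the south run carries 0.038 M.

| setting | north-west | south | flask |
|---|---|---|---|
| substrate | 0.025 M (fed, over 15 h) | 0.038 M (fed, over 15 h) | 0.050 M (fed, over 15 h) |
| gas | 3.9 mM (held) | 3.9 mM (held) | 3.9 mM (held) |
| remark | run made earlier | run made earlier |  |
| time |  |  | 5.0 d |

| run | time / d | open intermediate / % | target / % |
|---|---|---|---|
| north-west | 0.625 | 29.6 | 0 |
| north-west | 0.833 | 43.8 | 0 |
| north-west | 1.67 | 71.8 | 4.0 |
| north-west | 2.50 | 75.6 | 11.0 |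
| north-west | 4.00 | 62.1 | 28.5 |
| north-west | 6.00 | 39.4 | 52.5 |
| south | 0.625 | 30.0 | 0 |
| south | 0.833 | 43.3 | 0.2 |
| south | 1.67 | 69.7 | 4.3 |
| south | 2.50 | 71.9 | 11.2 |
| south | 4.00 | 61.8 | 25.2 |
| south | 6.00 | 40.2 | 45.9 |

(readings scatter by 0.5 percentage points)

1. time up to 5.0 d at which open intermediate stands highest
2. the amount of open intermediate, in percent of the substrate charged, at that time

- at the start none of the gas is in solution

Open intermediate rises first and target follows it in the readings, so we look at the gap: the fraction of the charge that is neither of these two. Averaged over the readings at 4.00 d and 6.00 d, it reads 8.75% in the north-west run and 13.4% in the south run. Divided by their charges, these give 3.50 /M and 3.53 /M. We carry their mean, 3.52 /M, as the loss slope: the fraction of the charge lost per molar charged, a selectivity loss that grows with the charge.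

At 2.50 d, target reads 11.0% in the north-west run and 11.2% in the south run. Open intermediate reads its highest there, 75.6% and 71.9%. Target differs between these runs by 0.2 percentage points, less than the drop of 3.7 points in open intermediate, so we put that drop down to the gap, though the slope predicts 4.6 points. For the flask, the extra charge costs 4.2 points against the south run. We therefore commit to 67.7% near 2.50 d.

The forecast gives 70.5% at 2.5 d, higher than our figure, and says “the peak is a little lower”.

The flask gives 70.7% at 2.25 d, above our figure, and at 2.50 d it holds 9.72% target against the south reading of 11.2%.

    substrate + open intermediate → side product (k = 0.00357 /M/min)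
    open intermediate + second intermediate → target (k = 0.00556 /M/min)
    gas ⇌ partner, rate k3*(csat - [partner]) (kL = 0.00301 /min)
    partner → second intermediate (k = 0.00282 /min)
    substrate → open intermediate (k = 8.46 × 10⁻⁴ /min)

In these percentages side product counts as two. The loss slope gives 17.6% for the flask, which holds 16.0% side product at 5.00 d. For a further flask charged with 0.085 M, the slope gives 29.9%, and at 5.00 d that flask holds 24.1%.

The earlier runs and the new flask were generated by integration with made-up constants; the scatter is artificial.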